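Ring A of the benzofuran (C3a–C7a) carries a free phenol at C4 and a methyl ether at C6, with the chiral side chain on C5 between them and the furan annulated across C3a–C7a. This is the substitution pattern that a heteroaryl ketene and an alkoxyalkyne assemble directly, so ring A is disconnected into those two partners. In one operation the key step forms C7–C7a, C4–C5, C6–C7 and C3a–C4 and closes ring A with the stereocenter already in place. Its precursors are a 2-aryl-3-(methoxycarbonyl)-5-(diazoacetyl)furan, with ring B as a bis-silyl ether, and a chiral-pool (R)-silyloxy methoxyalkyne. Silyl-only protection allows a single fluoride deprotection at the end.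

Key step: step 11

Remark: ring B is carried as its bis(triisopropylsilyl) ether, because the isopropenyl carbinol next to the C4 phenol is unlikely to tolerate the acid that acetal-type phenol protection would need for removal.

Step 1
Reactants: 1 2-acetylfuran
Product: 2 1-(4,5-dibromofuran-2-yl)ethan-1-one
Conditions: AlCl3 (3 equiv), Br2 (2.2 equiv), CH2Cl2, 0 °C → rt
Reagents that add atoms: bromine, BrBr
Why: Electrophilic aromatic bromination under swamping-catalyst conditions: the ketone is held as its AlCl3 complex, which blocks enolisation (no side-chain bromination) and should direct the two brominations to ring positions C4 and C5.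

Step 2
Reactants: 3 4-bromobenzene-1,3-diol
Product: 4 1-bromo-2,4-bis(triisopropylsilyloxy)benzene
Conditions: TIPSCl (2.4 equiv), imidazole (5 equiv), DMF, rt
Reagents that add atoms: chlorotri(propan-2-yl)silane, CC(C)[Si](Cl)(C(C)C)C(C)C
Why: Routine silylation of both phenols (silyl ether formation); the bulky triisopropylsilyl groups should resist the organometallic, basic and reductive steps ahead, are slow to undergo retro-Brook migration, and fall to fluoride together with the side-chain silyl ether at the end.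

Step 3
Reactants: 4 1-bromo-2,4-bis(triisopropylsilyloxy)benzene; 2 1-(4,5-dibromofuran-2-yl)ethan-1-one
Product: 7 1-{4-bromo-5-[2,4-bis(triisopropylsilyloxy)phenyl]furan-2-yl}ethan-1-one, via aryllithium 5 (not isolated), via arylzinc chloride 6 (not isolated)
Conditions: 4 (1.1 equiv), n-BuLi (1.1 equiv), THF, −78 °C; ZnCl2 (1.2 equiv), −78 °C → rt; then 2 (1.0 equiv), Pd(PPh3)4 (5 mol %), 50 °C
Reagents that add atoms: none
Why: Negishi cross-coupling: bromine–lithium exchange and transmetalation to zinc give a nucleophile that tolerates the methyl ketone, and oxidative addition of zerovalent palladium should take place selectively at the C5–Br bond (α to the ring oxygen and conjugated with the acetyl group), leaving C4–Br for step 4.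

Step 4
Reactants: 7 1-{4-bromo-5-[2,4-bis(triisopropylsilyloxy)phenyl]furan-2-yl}ethan-1-one
Product: 8 methyl 5-acetyl-2-[2,4-bis(triisopropylsilyloxy)phenyl]furan-3-carboxylate
Conditions: CO (1 atm), Pd(OAc)2 (5 mol %), Xantphos (10 mol %), Et3N (3 equiv), MeOH/toluene, 80 °C
Reagents that add atoms: carbon monoxide, [C-]#[O+]; methanol, CO
Why: Palladium-catalysed alkoxycarbonylation of the remaining heteroaryl bromide (oxidative addition, CO insertion, methanolysis of the acylpalladium) should install the C3 ester under weakly basic conditions that spare the ketone and the aryl silyl ethers.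

Step 5
Reactants: 8 methyl 5-acetyl-2-[2,4-bis(triisopropylsilyloxy)phenyl]furan-3-carboxylate
Product: 10 methyl 5-(diazoacetyl)-2-[2,4-bis(triisopropylsilyloxy)phenyl]furan-3-carboxylate, via trifluoroacetyl diketone 9 (not isolated)
Conditions: LiN(SiMe3)2 (1.1 equiv), THF, −78 °C; CF3CO2CH2CF3 (1.2 equiv); aq. HCl work-up; then MsN3 (1.5 equiv), Et3N (1.5 equiv), H2O (1 equiv), MeCN, rt
Reagents that add atoms: methanesulfonyl azide, CS(=O)(=O)N=[N+]=[N-]
Why: Detrifluoroacetylative diazo transfer (a deacylative Regitz reaction): the kinetic lithium enolate of the methyl ketone is C-trifluoroacetylated, and the activated 1,3-diketone 9 should accept the diazo group from the sulfonyl azide with loss of the trifluoroacetyl group, the furan ester having no α-hydrogen to interfere.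

Step 6
Reactants: 11 methyl (4R)-2,2-dimethyl-1,3-dioxolane-4-carboxylate
Product: 13 1-[(4R)-2,2-dimethyl-1,3-dioxolan-4-yl]ethan-1-one, via Weinreb amide 12 (not isolated)
Conditions: MeNH(OMe)·HCl (1.5 equiv), i-PrMgCl (3.0 equiv), THF, −20 °C; then MeMgBr (2.0 equiv), −20 → 0 °C; aq. NH4Cl
Reagents that add atoms: methylmagnesium bromide, C[Mg]Br
Why: Weinreb ketone synthesis in one flask: the magnesium amide converts the ester into amide 12, whose chelated tetrahedral adduct with MeMgBr should collapse to the methyl ketone only on work-up, and no bond to the α-alkoxy stereocenter is made or broken at these low temperatures.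

Step 7
Reactants: 13 1-[(4R)-2,2-dimethyl-1,3-dioxolan-4-yl]ethan-1-one
Product: 15 (2S)-3-methylbut-3-ene-1,2-diol, via isopropenyl dioxolane 14 (not isolated)
Conditions: Ph3PCH3Br (1.3 equiv), KN(SiMe3)2 (1.25 equiv), THF, −78 → 0 °C; then AcOH/H2O (4:1), 40 °C
Reagents that add atoms: methyltriphenylphosphonium bromide, C[P+](c1ccccc1)(c1ccccc1)c1ccccc1.[Br-]
Why: Wittig methylenation with the non-stabilised ylide (carbonyl addition outruns enolisation at low temperature) followed by aqueous-acid hydrolysis of the acetonide should give the diol, the stereocenter being untouched and changing its descriptor from R to S only because the CIP priorities change.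

Step 8
Reactants: 15 (2S)-3-methylbut-3-ene-1,2-diol
Product: 17 (2S)-2-(tert-butyldimethylsilyloxy)-3-methylbut-3-en-1-yl trifluoromethanesulfonate, via hydroxy triflate 16 (not isolated)
Conditions: Tf2O (1.05 equiv), 2,6-lutidine (3 equiv), CH2Cl2, −78 °C; then TBSOTf (1.2 equiv), −78 → 0 °C
Reagents that add atoms: trifluoromethanesulfonic anhydride, O=S(=O)(OS(=O)(=O)C(F)(F)F)C(F)(F)F; tert-butyldimethylsilyl trifluoromethanesulfonate, CC(C)(C)[Si](C)(C)OS(=O)(=O)C(F)(F)F
Why: Chemoselective sulfonylation then silylation in one pot: at −78 °C the primary hydroxyl should be triflated much faster than the secondary allylic one, and immediate silylation of the latter prevents epoxide formation from hydroxy triflate 16.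

Step 9
Reactants: 18 trichloroethylene
Product: 19 (E)-1,2-dichloro-1-methoxyethene
Conditions: MeOH (1.0 equiv), KH (1.05 equiv), THF, 0 °C; then 18, −50 °C → rt; distillation
Reagents that add atoms: methanol, CO
Why: Base-induced elimination of HCl from trichloroethylene and anti addition of methoxide/methanol to the dichloroacetylene so formed (a nucleophilic vinylic substitution by elimination–addition) should give the dichlorovinyl ether, whose geometry is of no consequence for step 10.

Step 10
Reactants: 19 (E)-1,2-dichloro-1-methoxyethene; 17 (2S)-2-(tert-butyldimethylsilyloxy)-3-methylbut-3-en-1-yl trifluoromethanesulfonate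
Product: 22 tert-butyl{[(3R)-6-methoxy-2-methylhex-1-en-5-yn-3-yl]oxy}dimethylsilane, via chloro(methoxy)ethyne 20 (not isolated), via lithium methoxyacetylide 21 (not isolated)
Conditions: 19 (1.5 equiv), n-BuLi (3.0 equiv), THF, −78 → −40 °C; then 17 (1.0 equiv), DMPU, −78 → 0 °C
Reagents that add atoms: none
Why: Dehydrochlorination and chlorine–lithium exchange turn 19 into lithium methoxyacetylide, which should displace the primary triflate by SN2 alkylation of an acetylide without touching the adjacent stereocenter (its descriptor becomes R only through changed CIP priorities), the methoxy group being chosen because it has no β-hydrogen for a later retro-ene loss.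

Step 11
Reactants: 10 methyl 5-(diazoacetyl)-2-[2,4-bis(triisopropylsilyloxy)phenyl]furan-3-carboxylate; 22 tert-butyl{[(3R)-6-methoxy-2-methylhex-1-en-5-yn-3-yl]oxy}dimethylsilane
Product: 27 methyl 2-[2,4-bis(triisopropylsilyloxy)phenyl]-5-[(2R)-2-(tert-butyldimethylsilyloxy)-3-methylbut-3-en-1-yl]-4-hydroxy-6-methoxy-1-benzofuran-3-carboxylate, via furylketene 23 (not isolated), via cyclobutenone 24 (not isolated), via dienylketene 25 (not isolated), via cyclohexadienone 26 (not isolated)
Conditions: 10 (1.0 equiv), 22 (1.5 equiv), hν (254 nm, low-pressure Hg lamp), ClCH2CH2Cl, rt; then 80 °C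
Reagents that add atoms: none
Why: Irradiation expels N2 and triggers a Wolff rearrangement (the furyl group shifts to the diazo carbon, forming C7–C7a) to furylketene 23, which should add [2+2] to ynol ether 22 (C4–C5 and C6–C7) to give cyclobutenone 24; four-electron conrotatory opening, by light or heat, gives dienylketene 25, whose ketene carbon closes onto the adjacent furan CH in a thermal six-electron disrotatory electrocyclization (C3a–C4), and enolisation of dienone 26 aromatises ring A. This is the diazo ketone (photochemical Wolff) form of the Danheiser benzannulation, a known reaction type for furyl and other heteroaryl diazo ketones with alkoxy- and siloxyalkynes. The one ring formed is the six-membered ring A, closed by 6π electrocyclization and not by an ionic or radical cyclisation. No lasting stereocenter is created (the sp3 centers of 24 and 26 disappear on aromatisation), and the (R)-carbinol center, two atoms away from the reacting alkyne carbon, is not touched. The regiochemistry needed follows from the polarisation of the ynol ether: its nucleophilic, chain-bearing carbon attacks the ketene carbonyl carbon, so OMe ends at C6 and the chain at C5, while ring closure can only occur at furan C4 of 10, the sole carbon neighbour of the ketene-bearing furan carbon (the other neighbour is oxygen). Excess alkyne should limit acylation of the product phenol by ketene, and the methoxy group cannot undergo retro-ene cleavage at 80 °C.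

Step 12
Reactants: 27 methyl 2-[2,4-bis(triisopropylsilyloxy)phenyl]-5-[(2R)-2-(tert-butyldimethylsilyloxy)-3-methylbut-3-en-1-yl]-4-hydroxy-6-methoxy-1-benzofuran-3-carboxylate
Product: 28 2-[2,4-bis(triisopropylsilyloxy)phenyl]-5-[(2R)-2-(tert-butyldimethylsilyloxy)-3-methylbut-3-en-1-yl]-3-(hydroxymethyl)-6-methoxy-1-benzofuran-4-ol
Conditions: i-Bu2AlH (4.5 equiv), CH2Cl2, −78 → 0 °C; aq. KNaC4H4O6 work-up
Reagents that add atoms: none
Why: Hydride reduction of the ester with i-Bu2AlH (the C4 phenol is first converted into an aluminium phenoxide, hence the excess) should give the primary alcohol while the silyl ethers, the aryl methyl ether and the isolated alkene are inert.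

Step 13
Reactants: 28 2-[2,4-bis(triisopropylsilyloxy)phenyl]-5-[(2R)-2-(tert-butyldimethylsilyloxy)-3-methylbut-3-en-1-yl]-3-(hydroxymethyl)-6-methoxy-1-benzofuran-4-ol
Product: 29 2-[2,4-bis(triisopropylsilyloxy)phenyl]-5-[(2R)-2-(tert-butyldimethylsilyloxy)-3-methylbut-3-en-1-yl]-4-hydroxy-6-methoxy-1-benzofuran-3-carbaldehyde
Conditions: MnO2 (15 equiv), CH2Cl2, rt
Reagents that add atoms: none
Why: Selective MnO2 oxidation of the activated benzofuran-3-ylmethanol (a benzylic-type alcohol) should stop at the aldehyde, which is stabilised by its hydrogen bond to C4–OH, and the secondary allylic alcohol cannot be oxidised because it is still silylated.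

Step 14
Reactants: 29 2-[2,4-bis(triisopropylsilyloxy)phenyl]-5-[(2R)-2-(tert-butyldimethylsilyloxy)-3-methylbut-3-en-1-yl]-4-hydroxy-6-methoxy-1-benzofuran-3-carbaldehyde
Product: 30 2-(2,4-dihydroxyphenyl)-4-hydroxy-5-[(2R)-2-hydroxy-3-methylbut-3-en-1-yl]-6-methoxy-1-benzofuran-3-carbaldehyde
Conditions: Bu4NF (5 equiv), AcOH (5 equiv), THF, 0 °C → rt
Reagents that add atoms: none
Why: Fluoride-mediated global desilylation should cleave the two aryl triisopropylsilyl ethers and the secondary tert-butyldimethylsilyl ether in one operation, the acetic acid buffer sparing the polyphenolic aldehyde from strongly basic phenoxide conditions and no acid strong enough to add C4–OH across the isopropenyl group being involved.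

Compound list
1 | 2-acetylfuran | CC(=O)c1ccco1 | starting material
2 | 1-(4,5-dibromofuran-2-yl)ethan-1-one | CC(=O)c1cc(Br)c(Br)o1 | intermediate
3 | 4-bromobenzene-1,3-diol | Oc1ccc(Br)c(O)c1 | starting material
4 | 1-bromo-2,4-bis(triisopropylsilyloxy)benzene | Brc1ccc(O[Si](C(C)C)(C(C)C)C(C)C)cc1O[Si](C(C)C)(C(C)C)C(C)C | intermediate
5 | [2,4-bis(triisopropylsilyloxy)phenyl]lithium | [Li]c1ccc(O[Si](C(C)C)(C(C)C)C(C)C)cc1O[Si](C(C)C)(C(C)C)C(C)C | intermediate
6 | [2,4-bis(triisopropylsilyloxy)phenyl]zinc chloride | Cl[Zn]c1ccc(O[Si](C(C)C)(C(C)C)C(C)C)cc1O[Si](C(C)C)(C(C)C)C(C)C | intermediate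
7 | 1-{4-bromo-5-[2,4-bis(triisopropylsilyloxy)phenyl]furan-2-yl}ethan-1-one | CC(=O)c1cc(Br)c(o1)-c2ccc(O[Si](C(C)C)(C(C)C)C(C)C)cc2O[Si](C(C)C)(C(C)C)C(C)C | intermediate
8 | methyl 5-acetyl-2-[2,4-bis(triisopropylsilyloxy)phenyl]furan-3-carboxylate | COC(=O)c1cc(C(C)=O)oc1-c2ccc(O[Si](C(C)C)(C(C)C)C(C)C)cc2O[Si](C(C)C)(C(C)C)C(C)C | intermediate
9 | methyl 2-[2,4-bis(triisopropylsilyloxy)phenyl]-5-(4,4,4-trifluoro-3-oxobutanoyl)furan-3-carboxylate | COC(=O)c1cc(C(=O)CC(=O)C(F)(F)F)oc1-c2ccc(O[Si](C(C)C)(C(C)C)C(C)C)cc2O[Si](C(C)C)(C(C)C)C(C)C | intermediate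
10 | methyl 5-(diazoacetyl)-2-[2,4-bis(triisopropylsilyloxy)phenyl]furan-3-carboxylate | COC(=O)c1cc(C(=O)C=[N+]=[N-])oc1-c2ccc(O[Si](C(C)C)(C(C)C)C(C)C)cc2O[Si](C(C)C)(C(C)C)C(C)C | intermediate
11 | methyl (4R)-2,2-dimethyl-1,3-dioxolane-4-carboxylate | CC1(C)OC[C@@H](O1)C(=O)OC | starting material
12 | (4R)-N-methoxy-N,2,2-trimethyl-1,3-dioxolane-4-carboxamide | CC1(C)OC[C@@H](O1)C(=O)N(C)OC | intermediate
13 | 1-[(4R)-2,2-dimethyl-1,3-dioxolan-4-yl]ethan-1-one | CC1(C)OC[C@@H](O1)C(C)=O | intermediate
14 | (4S)-2,2-dimethyl-4-(prop-1-en-2-yl)-1,3-dioxolane | CC1(C)OC[C@@H](O1)C(C)=C | intermediate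
15 | (2S)-3-methylbut-3-ene-1,2-diol | C=C(C)[C@H](O)CO | intermediate
16 | (2S)-2-hydroxy-3-methylbut-3-en-1-yl trifluoromethanesulfonate | C=C(C)[C@H](O)COS(=O)(=O)C(F)(F)F | intermediate
17 | (2S)-2-(tert-butyldimethylsilyloxy)-3-methylbut-3-en-1-yl trifluoromethanesulfonate | C=C(C)[C@H](O[Si](C)(C)C(C)(C)C)COS(=O)(=O)C(F)(F)F | intermediate
18 | trichloroethylene | ClC=C(Cl)Cl | starting material
19 | (E)-1,2-dichloro-1-methoxyethene | Cl/C=C(/Cl)OC | intermediate
20 | 1-chloro-2-methoxyethyne | COC#CCl | intermediate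
21 | (methoxyethynyl)lithium | [Li]C#COC | intermediate
22 | tert-butyl{[(3R)-6-methoxy-2-methylhex-1-en-5-yn-3-yl]oxy}dimethylsilane | C=C(C)[C@H](O[Si](C)(C)C(C)(C)C)CC#COC | intermediate
23 | methyl 2-[2,4-bis(triisopropylsilyloxy)phenyl]-5-(2-oxoethenyl)furan-3-carboxylate | COC(=O)c1cc(C=C=O)oc1-c2ccc(O[Si](C(C)C)(C(C)C)C(C)C)cc2O[Si](C(C)C)(C(C)C)C(C)C | intermediate
24 | methyl 2-[2,4-bis(triisopropylsilyloxy)phenyl]-5-{3-[(2R)-2-(tert-butyldimethylsilyloxy)-3-methylbut-3-en-1-yl]-2-methoxy-4-oxocyclobut-2-en-1-yl}furan-3-carboxylate (both epimers at the ring CH) | COC(=O)c1cc(C3C(=O)C(C[C@@H](O[Si](C)(C)C(C)(C)C)C(C)=C)=C3OC)oc1-c2ccc(O[Si](C(C)C)(C(C)C)C(C)C)cc2O[Si](C(C)C)(C(C)C)C(C)C | intermediate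
25 | methyl 2-[2,4-bis(triisopropylsilyloxy)phenyl]-5-{(1E)-3-[(2R)-2-(tert-butyldimethylsilyloxy)-3-methylbut-3-en-1-yl]-2-methoxy-4-oxobuta-1,3-dien-1-yl}furan-3-carboxylate (the isomer able to cyclise) | O=C=C(C[C@@H](O[Si](C)(C)C(C)(C)C)C(C)=C)/C(OC)=C\c1cc(C(=O)OC)c(o1)-c2ccc(O[Si](C(C)C)(C(C)C)C(C)C)cc2O[Si](C(C)C)(C(C)C)C(C)C | intermediate
26 | methyl 2-[2,4-bis(triisopropylsilyloxy)phenyl]-5-[(2R)-2-(tert-butyldimethylsilyloxy)-3-methylbut-3-en-1-yl]-6-methoxy-4-oxo-3a,4-dihydro-1-benzofuran-3-carboxylate (both epimers at C3a) | COC(=O)C1=C(c2ccc(O[Si](C(C)C)(C(C)C)C(C)C)cc2O[Si](C(C)C)(C(C)C)C(C)C)OC2=CC(OC)=C(C[C@@H](O[Si](C)(C)C(C)(C)C)C(C)=C)C(=O)C12 | intermediate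
27 | methyl 2-[2,4-bis(triisopropylsilyloxy)phenyl]-5-[(2R)-2-(tert-butyldimethylsilyloxy)-3-methylbut-3-en-1-yl]-4-hydroxy-6-methoxy-1-benzofuran-3-carboxylate | C=C(C)[C@H](O[Si](C)(C)C(C)(C)C)Cc1c(OC)cc2oc(-c3ccc(O[Si](C(C)C)(C(C)C)C(C)C)cc3O[Si](C(C)C)(C(C)C)C(C)C)c(C(=O)OC)c2c1O | intermediate
28 | 2-[2,4-bis(triisopropylsilyloxy)phenyl]-5-[(2R)-2-(tert-butyldimethylsilyloxy)-3-methylbut-3-en-1-yl]-3-(hydroxymethyl)-6-methoxy-1-benzofuran-4-ol | C=C(C)[C@H](O[Si](C)(C)C(C)(C)C)Cc1c(OC)cc2oc(-c3ccc(O[Si](C(C)C)(C(C)C)C(C)C)cc3O[Si](C(C)C)(C(C)C)C(C)C)c(CO)c2c1O | intermediate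
29 | 2-[2,4-bis(triisopropylsilyloxy)phenyl]-5-[(2R)-2-(tert-butyldimethylsilyloxy)-3-methylbut-3-en-1-yl]-4-hydroxy-6-methoxy-1-benzofuran-3-carbaldehyde | C=C(C)[C@H](O[Si](C)(C)C(C)(C)C)Cc1c(OC)cc2oc(-c3ccc(O[Si](C(C)C)(C(C)C)C(C)C)cc3O[Si](C(C)C)(C(C)C)C(C)C)c(C=O)c2c1O | intermediate
30 | 2-(2,4-dihydroxyphenyl)-4-hydroxy-5-[(2R)-2-hydroxy-3-methylbut-3-en-1-yl]-6-methoxy-1-benzofuran-3-carbaldehyde | C=C(C)[C@H](O)Cc1c(OC)cc2oc(-c3ccc(O)cc3O)c(C=O)c2c1O | target

Total step count: 14. Longest linear sequence: 8 steps (for example steps 2, 3, 4, 5, 11, 12, 13, 14; the alkyne branch, steps 6, 7, 8, 10, is equally long).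

Steps most likely to fail

Step 11 (key step). The furylketene may be intercepted by the phenol already formed (O-acylation), or the strongly absorbing 2-arylfuran chromophore may screen the diazo ketone and photodegrade, so that too little material reaches the electrocyclization. The fallback sets out from 10 and comes back at 27; it generates the same ketene without light and takes the cascade apart. A silver-catalysed Wolff rearrangement of 10 in wet THF (PhCO2Ag, Et3N, THF/H2O, rt; Arndt–Eistert homologation) would give {5-[2,4-bis(triisopropylsilyloxy)phenyl]-4-(methoxycarbonyl)furan-2-yl}acetic acid F1. Oxalyl chloride with catalytic DMF would convert it into methyl 5-(2-chloro-2-oxoethyl)-2-[2,4-bis(triisopropylsilyloxy)phenyl]furan-3-carboxylate F2. Slow addition of Et3N to F2 and alkyne 22 in CH2Cl2 would release ketene 23 at low concentration and give cyclobutenone 24, which would be isolated this time and heated in toluene at 110 °C to ring-open, electrocyclise and tautomerise to 27.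

Step 10. The alkoxyacetylide is a sluggish nucleophile and the triflate is β-branched and β-oxygenated, so displacement may lose out to elimination of triflate or to decay of the acetylide on warming. The fallback sets out from 15 and comes back at 22; it opens an epoxide instead of displacing a sulfonate. Diol 15 would be closed to (2S)-2-(prop-1-en-2-yl)oxirane F3 (NaH, N-tosylimidazole, THF, 0 °C → rt; the stereocenter is not involved). F3 would be opened at its CH2 carbon by acetylide 21 in the presence of BF3·OEt2 (THF, −78 °C) to give (3R)-6-methoxy-2-methylhex-1-en-5-yn-3-ol F4, and silylation (TBSCl, imidazole, DMF) would give 22. Competing attack at the allylic epoxide carbon is the process to watch in this variant.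

Step 4. Oxidative addition at the C4–Br bond, shielded by the twisted ortho-silyloxyaryl group, may be slow, so that protodebromination or catalyst decomposition outruns CO insertion. The fallback sets out from 7 and comes back at 8; it introduces the ester through an organolithium. Ketone 7 would be masked as 2-{4-bromo-5-[2,4-bis(triisopropylsilyloxy)phenyl]furan-2-yl}-2-methyl-1,3-dioxolane F5 (ethylene glycol, TsOH cat., benzene, reflux with removal of water). Bromine–lithium exchange and acylation (t-BuLi, THF, −78 °C; then ClCO2Me) would give methyl 2-[2,4-bis(triisopropylsilyloxy)phenyl]-5-(2-methyl-1,3-dioxolan-2-yl)furan-3-carboxylate F6, and mild aqueous acid (1 M HCl, acetone, rt) would unmask the ketone to give 8.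

Further compounds
F1 | step 11 | {5-[2,4-bis(triisopropylsilyloxy)phenyl]-4-(methoxycarbonyl)furan-2-yl}acetic acid | OC(=O)Cc1cc(C(=O)OC)c(o1)-c2ccc(O[Si](C(C)C)(C(C)C)C(C)C)cc2O[Si](C(C)C)(C(C)C)C(C)C
F2 | step 11 | methyl 5-(2-chloro-2-oxoethyl)-2-[2,4-bis(triisopropylsilyloxy)phenyl]furan-3-carboxylate | ClC(=O)Cc1cc(C(=O)OC)c(o1)-c2ccc(O[Si](C(C)C)(C(C)C)C(C)C)cc2O[Si](C(C)C)(C(C)C)C(C)C
F3 | step 10 | (2S)-2-(prop-1-en-2-yl)oxirane | C=C(C)[C@H]1CO1
F4 | step 10 | (3R)-6-methoxy-2-methylhex-1-en-5-yn-3-ol | C=C(C)[C@H](O)CC#COC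
F5 | step 4 | 2-{4-bromo-5-[2,4-bis(triisopropylsilyloxy)phenyl]furan-2-yl}-2-methyl-1,3-dioxolane | CC1(OCCO1)c2cc(Br)c(o2)-c3ccc(O[Si](C(C)C)(C(C)C)C(C)C)cc3O[Si](C(C)C)(C(C)C)C(C)C
F6 | step 4 | methyl 2-[2,4-bis(triisopropylsilyloxy)phenyl]-5-(2-methyl-1,3-dioxolan-2-yl)furan-3-carboxylate | CC1(OCCO1)c2cc(C(=O)OC)c(o2)-c3ccc(O[Si](C(C)C)(C(C)C)C(C)C)cc3O[Si](C(C)C)(C(C)C)C(C)C
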